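## Retrosynthetic overview

1. The target isoflavone is opened at the O1–C2 bond of ring C and the C2 methine is excised. This gives a diprenylated pentahydroxydeoxybenzoin plus tert-butyl isocyanide as a one-carbon donor; the C–O ring closure is the final, key event.
2. The diprenylated deoxybenzoin is cut at its two C-prenyl bonds on the symmetric acylphloroglucinol ring A (prenyl bromide). Because ring A is symmetric, either ortho hydroxyl closes to the same 6,8-diprenyl isomer.
3. The deoxybenzoin is cut at the aryl ketone bond into phloroglucinol (ring A) and 2,4-dihydroxyphenylacetic acid (ring B).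
4. Ring order: rings A and B are purchased; ring C (the 4-pyranone) is the only ring formed, in the last step. No protecting groups are used.

Assumption: the target has no stereocentre and no stereogenic double bond (it is achiral), so the compound itself is the required single stereoisomer and no asymmetric step is needed.

## Route

Step 1
Reactants: 1 phloroglucinol; 2 2,4-dihydroxyphenylacetic acid
Product: 3 2-(2,4-dihydroxyphenyl)-1-(2,4,6-trihydroxyphenyl)ethan-1-one
Conditions: BF3·OEt2 (neat, about 6 equiv), 75 °C, 1.5 h, Ar; then aq. NaOAc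
Reagents that add atoms: none
Why: Friedel–Crafts (Nencki-type) C-acylation, in which BF3 activates the acid (or the benzofuranone lactone it forms in the flask) toward the very nucleophilic phloroglucinol and the product is held as a deactivated BF2 chelate so that acylation stops at the mono-ketone; no stereocentre is formed.

Step 2
Reactants: 3 2-(2,4-dihydroxyphenyl)-1-(2,4,6-trihydroxyphenyl)ethan-1-one; 4 prenyl bromide
Product: 5 2-(2,4-dihydroxyphenyl)-1-[2,4,6-trihydroxy-3,5-bis(3-methylbut-2-en-1-yl)phenyl]ethan-1-one
Conditions: prenyl bromide (2 × 1.1 equiv), 10% aq. KOH (2 × 1.1 equiv, added in two portions), 0 °C, 2 h, Ar; then 1 M HCl to pH 3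
Reagents that add atoms: prenyl bromide (4), CC(C)=CCBr
Why: Base-mediated C-alkylation (SN2, the classical aqueous-alkali C-prenylation of acylphloroglucinols) of the ring A anion, which is the most acidic site (pKa about 8) and the most carbon-nucleophilic one in water, so that with portionwise base the two equivalent free positions of ring A are prenylated while the less acidic ring B resorcinol stays largely protonated; no stereocentre is formed.

Step 3
Reactants: 5 2-(2,4-dihydroxyphenyl)-1-[2,4,6-trihydroxy-3,5-bis(3-methylbut-2-en-1-yl)phenyl]ethan-1-one; 6 tert-butyl isocyanide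
Product: 9 5,7-dihydroxy-3-(2,4-dihydroxyphenyl)-6,8-bis(3-methylbut-2-en-1-yl)-4H-chromen-4-one, via tert-butylamino enaminone 7 (not isolated), via 2-(tert-butylamino)isoflavanone 8 (not isolated)
Conditions: t-BuNC (3 equiv), Cu2O (10 mol%), 1,4-dioxane, 80 °C, 12 h, Ar; then AcOH, 60 °C, 1 h
Reagents that add atoms: tert-butyl isocyanide (6), CC(C)(C)[N+]#[C-]
Why: Proposed new method: a monovalent copper catalyst (Cu2O) forms a copper enolate at the doubly activated benzylic methylene of 5, 1,1-insertion of the isocyanide carbon and proton transfer give the vinylogous amide 7 (Saegusa-type copper-catalysed isocyanide insertion into an acidic C–H bond, not yet shown on 2-hydroxydeoxybenzoins), the flanking ring A phenol then closes ring C by 6-endo-trig conjugate addition to make the O1–C2 bond (aminal 8), and acetic acid drives β-elimination of tert-butylamine to the aromatic 4-pyranone, so the isocyanide serves as a neutral, non-methylating methine donor; the closest known reaction type is the enaminone (amide acetal) isoflavone ring closure, the two ortho hydroxyls of ring A are equivalent so only one regioisomer can form, and no stereocentre remains.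

## Compound list

1 | phloroglucinol (benzene-1,3,5-triol) | Oc1cc(O)cc(O)c1 | starting material
2 | 2,4-dihydroxyphenylacetic acid | OC(=O)Cc1ccc(O)cc1O | starting material
3 | 2-(2,4-dihydroxyphenyl)-1-(2,4,6-trihydroxyphenyl)ethan-1-one | O=C(Cc1ccc(O)cc1O)c1c(O)cc(O)cc1O | intermediate
4 | prenyl bromide (1-bromo-3-methylbut-2-ene) | CC(C)=CCBr | starting material
5 | 2-(2,4-dihydroxyphenyl)-1-[2,4,6-trihydroxy-3,5-bis(3-methylbut-2-en-1-yl)phenyl]ethan-1-one | O=C(Cc1ccc(O)cc1O)c1c(O)c(CC=C(C)C)c(O)c(CC=C(C)C)c1O | intermediate
6 | tert-butyl isocyanide | CC(C)(C)[N+]#[C-] | starting material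
7 | 3-(tert-butylamino)-2-(2,4-dihydroxyphenyl)-1-[2,4,6-trihydroxy-3,5-bis(3-methylbut-2-en-1-yl)phenyl]prop-2-en-1-one (alkene geometry not defined; both isomers close) | CC(C)(C)NC=C(c1ccc(O)cc1O)C(=O)c1c(O)c(CC=C(C)C)c(O)c(CC=C(C)C)c1O | intermediate
8 | 2-(tert-butylamino)-3-(2,4-dihydroxyphenyl)-5,7-dihydroxy-6,8-bis(3-methylbut-2-en-1-yl)chroman-4-one (racemic diastereomer mixture; both centres are lost on elimination) | CC(C)(C)NC1Oc2c(CC=C(C)C)c(O)c(CC=C(C)C)c(O)c2C(=O)C1c1ccc(O)cc1O | intermediate
9 | 5,7-dihydroxy-3-(2,4-dihydroxyphenyl)-6,8-bis(3-methylbut-2-en-1-yl)-4H-chromen-4-one (6,8-diprenyl-2'-hydroxygenistein, achiral) | CC(C)=CCc1c(O)c(CC=C(C)C)c2occ(-c3ccc(O)cc3O)c(=O)c2c1O | target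

## Step count and risks

Total step count: 3. Longest linear sequence: 3 steps (1 → 3 → 5 → 9).

Risk ranking: step 3 is the most likely to fail, then step 2, then step 1. The fallbacks are given in route order because the second builds on the first.

**Step 1.** The free 2-hydroxyphenylacetic acid may lactonise or self-acylate under BF3·OEt2, and 3 may cyclodehydrate through its ring B ortho hydroxyl to a 2-arylbenzofuran.

Fallback (sets out from 1, comes back at 3): the classical Hoesch route with ring B benzyl-protected. Commercial 2,4-bis(benzyloxy)benzaldehyde F1 is homologated by van Leusen reductive cyanation with p-toluenesulfonylmethyl isocyanide (TosMIC, t-BuOK, DME, −40 °C; then MeOH, reflux) to 2-[2,4-bis(benzyloxy)phenyl]acetonitrile F2. Hoesch acylation of 1 with F2 (ZnCl2, HCl gas, Et2O, 0 °C; then H2O, reflux) gives 2-[2,4-bis(benzyloxy)phenyl]-1-(2,4,6-trihydroxyphenyl)ethan-1-one F3. Hydrogenolysis (H2, Pd/C, EtOAc–MeOH, rt) then gives 3; no prenyl group is present yet, so this is safe.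

**Step 2.** Chemoselectivity rests on the acidity difference between rings A and B. Likely by-products are the mono-prenyl compound (recyclable), the dearomatised triprenyl compound, O-prenyl ethers and ring B alkylation; a modest yield (about 30–40%) is expected.

Fallback (sets out from 1, comes back at 5): ring A selectivity is enforced by protection and no longer by pKa. The dibenzyl ether F3, made from 1 as in the fallback above, is diprenylated under the same aqueous KOH and prenyl bromide conditions to give 2-[2,4-bis(benzyloxy)phenyl]-1-[2,4,6-trihydroxy-3,5-bis(3-methylbut-2-en-1-yl)phenyl]ethan-1-one F4. The benzyl ethers are then removed by catalytic transfer hydrogenolysis (Pd/C, cyclohexa-1,4-diene, EtOH, rt), stopped at full conversion to spare the trisubstituted alkenes, to give 5.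

**Step 3 (the proposed new step).** Three things could go wrong:
- The free phenols may add isocyanide reversibly to give aryl formimidates. Excess isocyanide and the acetic acid finish are meant to absorb this.
- The polyphenol may bind and deactivate the copper.
- The ring B ortho hydroxyl could close to the isomeric 3-aroylbenzofuran. This is a disfavoured 5-endo closure, and the acid finish should equilibrate it toward the chelated chromone.

Fallback (sets out from 5, comes back at 9): known amide-acetal chemistry. Compound 5 is warmed with N,N-dimethylformamide dimethyl acetal (1.3 equiv, THF, 50 °C) to give 3-(dimethylamino)-2-(2,4-dihydroxyphenyl)-1-[2,4,6-trihydroxy-3,5-bis(3-methylbut-2-en-1-yl)phenyl]prop-2-en-1-one F5. F5 is closed to 9 with AcOH at 60 °C by conjugate addition of the ring A phenol and loss of dimethylamine. The acetal is kept near stoichiometric to limit O-methylation of the phenols.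

## Further compounds

F1 | step 1 | 2,4-bis(benzyloxy)benzaldehyde | O=Cc1ccc(OCc2ccccc2)cc1OCc1ccccc1
F2 | step 1 | 2-[2,4-bis(benzyloxy)phenyl]acetonitrile | N#CCc1ccc(OCc2ccccc2)cc1OCc1ccccc1
F3 | step 1 | 2-[2,4-bis(benzyloxy)phenyl]-1-(2,4,6-trihydroxyphenyl)ethan-1-one | O=C(Cc1ccc(OCc2ccccc2)cc1OCc1ccccc1)c1c(O)cc(O)cc1O
F4 | step 2 | 2-[2,4-bis(benzyloxy)phenyl]-1-[2,4,6-trihydroxy-3,5-bis(3-methylbut-2-en-1-yl)phenyl]ethan-1-one | O=C(Cc1ccc(OCc2ccccc2)cc1OCc1ccccc1)c1c(O)c(CC=C(C)C)c(O)c(CC=C(C)C)c1O
F5 | step 3 | 3-(dimethylamino)-2-(2,4-dihydroxyphenyl)-1-[2,4,6-trihydroxy-3,5-bis(3-methylbut-2-en-1-yl)phenyl]prop-2-en-1-one | CN(C)C=C(c1ccc(O)cc1O)C(=O)c1c(O)c(CC=C(C)C)c(O)c(CC=C(C)C)c1O
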